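**Plan**

1. Locants used below (daucane numbering): C1 = ring-fusion C(CH3), C2/C3 = CH2, C4 = CH(iPr), C5 = ring-fusion C(OH), C6/C7 = CH2, C8 = C(CH3)=, C9 = =CH, C10 = CH–O(acyl).
2. Cuts: the ester C–O bond; C10–H (back to the C10 ketone); the C9–C10 bond, which takes C9 out of the seven-membered ring and leaves a cis-hydrindanone (six-membered ring C1–C10–C8–C7–C6–C5) carrying C9 as an iodomethyl group on C8; the C4–C5 bond (ketone-ene), back to an achiral 2,2-disubstituted cyclohexane-1,3-dione; then the C4=C(CH3)2 olefination and the C1–C2 Michael bond.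
3. Forward: the side chain is attached to C1 of 2-methylcyclohexane-1,3-dione; the five-membered ring closes by ene attack of C4 on one dione carbonyl (C5); C8 is methylated and iodomethylated; the six-membered ring is widened to the seven-membered ring by radical insertion of C9 between C8 and C10; dehydrogenation, C10 reduction and acylation finish. The helpers (ketone oxidation level at C10, iodide, transient cyclopropane) are all consumed on the way.
4. Enabling feature: C1 lies between two oxygen-bearing carbons (C10 and C5), the pattern of a 2-methyl-1,3-dione, and the C10 carbonyl has only one enolisable flank (C8, since C1 is quaternary). A CH2 radical on C8 is therefore 1,3 to the carbonyl carbon, and its acyl shift can only give the C10–C9–C8(CH3) unit of the seven-membered ring.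
5. Stereochemistry: the ene step sets C1, C5 and C4 together (the catalyst picks one of two enantiotopic carbonyls, the tether forces cis fusion, the cyclic hydrogen transfer puts OH and isopropenyl cis); C10 comes from a reagent-controlled oxazaborolidine reduction; the transient C8 centre is erased.

Key step: step 8

Remark: compounds 10, 12, 13 and 17 are carried as epimer mixtures at daucane C8 (sp2 after step 9), and their SMILES leave that centre open. Systematic names use indene or azulene locants (daucane C10 = C4 of the indenone and azulenone, C1 = C3a, C5 = C7a or C8a, C4 = C1, C8 = indene C5 = azulene C6).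

**Route**

Step 1
Reactants: 1 2-methylcyclohexane-1,3-dione; 2 acrolein (prop-2-enal)
Product: 3 3-(1-methyl-2,6-dioxocyclohexyl)propanal
Conditions: acrolein (1.5 equiv), H2O, rt
Reagents that add atoms: none
Why: Michael addition of the enolised 2-alkyl-1,3-dione to a soft acceptor gives clean C-alkylation (no O-alkylation as with alkyl halides) and forms the C1–C2 bond at the future quaternary, still prochiral, carbon.

Step 2
Reactants: 3; 4 isopropyltriphenylphosphonium iodide
Product: 6 2-methyl-2-(4-methylpent-3-en-1-yl)cyclohexane-1,3-dione, via propan-2-ylidene(triphenyl)phosphorane 5 (not isolated)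
Conditions: 4, n-BuLi, THF, 0 °C; then 3, −78 → 0 °C
Reagents that add atoms: none
Why: Wittig olefination, in which the non-stabilised ylide should take the aldehyde at −78 °C far faster than the two hindered neopentyl-type ring ketones, and the trisubstituted alkene formed has no geometry to control.

Step 3
Reactants: 6
Product: 7 (1R,3aS,7aS)-7a-hydroxy-3a-methyl-1-(prop-1-en-2-yl)octahydro-4H-inden-4-one
Conditions: Cu(SbF6)2 (10 mol %, from CuCl2 and AgSbF6), t-Bu-box [2,2'-(propane-2,2-diyl)bis(4-tert-butyl-4,5-dihydrooxazole), antipode chosen for the (1R,3aS,7aS) product], 4 Å MS, CH2Cl2, −20 °C → rt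
Reagents that add atoms: none
Why: Proposed new method: the two dione oxygens should chelate the divalent copper centre, which activates both C=O groups while the C2-symmetric ligand shields diagonally opposite quadrants, so the tethered trisubstituted alkene carbon C4 can reach only one of the two enantiotopic carbonyl carbons (C5); the bond forms in a concerted ketone-ene transition state in which an isopropylidene methyl hydrogen passes to the carbonyl oxygen (hence OH and isopropenyl cis) and the three-atom tether from C1 forces cis ring fusion (CH3 and OH cis), so all three stereocentres follow from the carbonyl choice; the closest known reaction types are Me2AlCl-promoted intramolecular ketone-ene cyclisation of keto-olefins and bis(oxazoline)-copper-catalysed enantioselective carbonyl-ene reactions of chelating 1,2-dicarbonyl compounds; which ligand antipode gives the drawn enantiomer cannot be predicted safely and is to be settled in the first run (both antipodes are commercial).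

Step 4
Reactants: 7
Product: 8 (1R,3aS,7aS)-7a-hydroxy-3a-methyl-1-(propan-2-yl)octahydro-4H-inden-4-one
Conditions: H2 (1 atm), RhCl(PPh3)3 (5 mol %), benzene, rt
Reagents that add atoms: none
Why: homogeneous hydrogenation with Wilkinson's catalyst should saturate the 1,1-disubstituted alkene without touching the ketone and, unlike Pd/C, without moving the double bond to the isopropylidene position, so C4 is not scrambled.

Step 5
Reactants: 8
Product: 10 (1R,3aS,7aS)-7a-hydroxy-3a,5-dimethyl-1-(propan-2-yl)octahydro-4H-inden-4-one (both C-5 epimers), via dilithium enolate alkoxide 9 (not isolated)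
Conditions: LDA (2.2 equiv), THF, −78 °C; MeI (1.1 equiv), −78 → −20 °C
Reagents that add atoms: iodomethane, CI
Why: enolate alkylation, regiospecific because the C10 ketone can enolise only toward C8 (C1 is quaternary) and the hindered tertiary lithium alkoxide is not methylated at low temperature; the new C8 centre is left uncontrolled because it is erased in step 9.

Step 6
Reactants: 10
Product: 12 (1R,3aS,7aS)-7a-hydroxy-5-(hydroxymethyl)-3a,5-dimethyl-1-(propan-2-yl)octahydro-4H-inden-4-one (both C-5 epimers), via dilithium enolate alkoxide 11 (not isolated)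
Conditions: LDA (2.2 equiv), THF, −78 → 0 °C; CH2O gas (from cracked paraformaldehyde), −78 °C; aq. NH4Cl at −78 °C
Reagents that add atoms: formaldehyde, C=O
Why: aldol addition of the fully substituted enolate to monomeric formaldehyde, the smallest carbonyl electrophile, puts the future C9 on C8 as CH2OH, and the cold quench prevents retro-aldol loss of formaldehyde.

Step 7
Reactants: 12
Product: 13 (1R,3aS,7aS)-7a-hydroxy-5-(iodomethyl)-3a,5-dimethyl-1-(propan-2-yl)octahydro-4H-inden-4-one (both C-5 epimers)
Conditions: PPh3, I2, imidazole, toluene, 80 °C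
Reagents that add atoms: iodine, II
Why: Appel-type iodination should convert the primary neopentyl-type alcohol while the hindered tertiary ring-fusion alcohol stays untouched, and the β-iodo ketone cannot eliminate because C8 carries no hydrogen.

Step 8
Reactants: 13
Product: 17 (1R,3aS,8aS)-8a-hydroxy-3a,6-dimethyl-1-(propan-2-yl)octahydroazulen-4(1H)-one (both C-6 epimers), via primary alkyl radical 14 (not isolated), via cyclopropyloxyl radical 15 (not isolated), via tertiary alkyl radical 16 (not isolated)
Conditions: Bu3SnH (1.3 equiv), AIBN (0.2 equiv), syringe pump over 8 h into 13 (0.01 M), benzene, 80 °C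
Reagents that add atoms: none
Why: Bu3Sn• abstracts iodine from 13, and the primary radical 14 (C9) adds 3-exo-trig to the carbon of the neighbouring ketone (C10), which forms the C9–C10 bond and gives cyclopropyloxyl radical 15; β-scission of the old ring bond C10–C8 then opens the three-membered ring outward to the seven-membered ketone as tertiary radical 16, which takes hydrogen from Bu3SnH. The closest known reaction type is the Dowd–Beckwith one-carbon ring expansion of 2-(halomethyl)cycloalkanones (radical 1,2-acyl shift). The seven-membered ring is thus closed by a 3-exo-trig attack on C=O followed by fragmentation, a net insertion of C9 between C8 and C10 of the six-membered ring. The only new stereocentre, C8, comes from unselective hydrogen transfer and is erased in step 9, while C1, C4 and C5 are not touched. The step needs the rearrangement to outrun direct reduction of 14, which the low standing tin hydride concentration should secure, and it needs cleavage of C10–C8 and not C10–C1, which is secured because the former gives a tertiary radical and an unstrained ketone whereas the latter would leave a cyclopropanone.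

Step 9
Reactants: 17
Product: 18 (1R,3aS,8aS)-8a-hydroxy-3a,6-dimethyl-1-(propan-2-yl)-2,3,3a,7,8,8a-hexahydroazulen-4(1H)-one
Conditions: 2-iodoxybenzoic acid (IBX, 1.5 equiv), DMSO–toluene, 70 °C
Reagents that add atoms: none
Why: IBX dehydrogenation of the ketone through its enol, regiospecific because only C9 can enolise, so both C8 epimers should converge on the C8=C9 enone, and the tertiary alcohol is inert to IBX.

Step 10
Reactants: 18
Product: 20 (1R,3aR,4S,8aS)-3a,6-dimethyl-1-(propan-2-yl)-1,2,3,3a,4,7,8,8a-octahydroazulene-4,8a-diol, via catechol borate 19 (not isolated)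
Conditions: catecholborane (1.1 equiv), toluene, rt; then (R)-2-methyl-CBS-oxazaborolidine (0.5 equiv), catecholborane (2 equiv), −78 → −40 °C; MeOH, pH 7 buffer
Reagents that add atoms: none
Why: Corey–Bakshi–Shibata reduction under reagent control, in which the tertiary hydroxyl is first capped as a B–H-free catechol borate (this blocks the face of the angular groups and excludes internal hydride delivery) and the (R)-oxazaborolidine, reading the quaternary C1 as the large and the vinylic C9 as the small carbonyl substituent, should deliver hydride to the opposite face of C10 to give the 4S alcohol cis to the angular CH3 and OH, with 1,2-addition expected for this β,β-disubstituted enone.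

Step 11
Reactants: 20; 21 4-methoxybenzoyl chloride
Product: 22 (1R,3aR,4S,8aS)-8a-hydroxy-3a,6-dimethyl-1-(propan-2-yl)-1,2,3,3a,4,7,8,8a-octahydroazulen-4-yl 4-methoxybenzoate
Conditions: 21 (1.3 equiv), Et3N, DMAP (0.2 equiv), CH2Cl2, 0 °C → rt
Reagents that add atoms: none
Why: DMAP-catalysed acylation should esterify the secondary allylic hydroxyl only, since the tertiary ring-fusion hydroxyl is too hindered, and no stereocentre is touched.

**Compound list**

1 | 2-methylcyclohexane-1,3-dione | CC1C(=O)CCCC1=O | starting material
2 | acrolein (prop-2-enal) | C=CC=O | starting material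
3 | 3-(1-methyl-2,6-dioxocyclohexyl)propanal | CC1(CCC=O)C(=O)CCCC1=O | intermediate
4 | isopropyltriphenylphosphonium iodide | CC(C)[P+](c1ccccc1)(c1ccccc1)c1ccccc1.[I-] | starting material
5 | propan-2-ylidene(triphenyl)phosphorane (not isolated) | CC(C)=P(c1ccccc1)(c1ccccc1)c1ccccc1 | intermediate
6 | 2-methyl-2-(4-methylpent-3-en-1-yl)cyclohexane-1,3-dione | CC(C)=CCCC1(C)C(=O)CCCC1=O | intermediate
7 | (1R,3aS,7aS)-7a-hydroxy-3a-methyl-1-(prop-1-en-2-yl)octahydro-4H-inden-4-one | O=C1CCC[C@]2(O)[C@@H](C(C)=C)CC[C@]12C | intermediate
8 | (1R,3aS,7aS)-7a-hydroxy-3a-methyl-1-(propan-2-yl)octahydro-4H-inden-4-one | O=C1CCC[C@]2(O)[C@@H](C(C)C)CC[C@]12C | intermediate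
9 | dilithium enolate alkoxide of 8 (not isolated) | [Li]OC1=CCC[C@]2(O[Li])[C@@H](C(C)C)CC[C@]12C | intermediate
10 | (1R,3aS,7aS)-7a-hydroxy-3a,5-dimethyl-1-(propan-2-yl)octahydro-4H-inden-4-one, both C-5 epimers | O=C1C(C)CC[C@]2(O)[C@@H](C(C)C)CC[C@]12C | intermediate
11 | dilithium enolate alkoxide of 10 (not isolated) | [Li]OC1=C(C)CC[C@]2(O[Li])[C@@H](C(C)C)CC[C@]12C | intermediate
12 | (1R,3aS,7aS)-7a-hydroxy-5-(hydroxymethyl)-3a,5-dimethyl-1-(propan-2-yl)octahydro-4H-inden-4-one, both C-5 epimers | O=C1C(C)(CO)CC[C@]2(O)[C@@H](C(C)C)CC[C@]12C | intermediate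
13 | (1R,3aS,7aS)-7a-hydroxy-5-(iodomethyl)-3a,5-dimethyl-1-(propan-2-yl)octahydro-4H-inden-4-one, both C-5 epimers | O=C1C(C)(CI)CC[C@]2(O)[C@@H](C(C)C)CC[C@]12C | intermediate
14 | primary alkyl radical (C9) from 13 by iodine abstraction (not isolated) | O=C1C(C)([CH2])CC[C@]2(O)[C@@H](C(C)C)CC[C@]12C | intermediate
15 | cyclopropyloxyl radical with the C9–C10 bond formed (not isolated) | [O]C13CC3(C)CC[C@]2(O)[C@@H](C(C)C)CC[C@]12C | intermediate
16 | ring-enlarged tertiary alkyl radical at C8 (not isolated) | O=C1C[C](C)CC[C@]2(O)[C@@H](C(C)C)CC[C@]12C | intermediate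
17 | (1R,3aS,8aS)-8a-hydroxy-3a,6-dimethyl-1-(propan-2-yl)octahydroazulen-4(1H)-one, both C-6 epimers | O=C1CC(C)CC[C@]2(O)[C@@H](C(C)C)CC[C@]12C | intermediate
18 | (1R,3aS,8aS)-8a-hydroxy-3a,6-dimethyl-1-(propan-2-yl)-2,3,3a,7,8,8a-hexahydroazulen-4(1H)-one | O=C1C=C(C)CC[C@]2(O)[C@@H](C(C)C)CC[C@]12C | intermediate
19 | catechol borate of the tertiary hydroxyl of 18 (not isolated) | O=C1C=C(C)CC[C@]2(OB3Oc4ccccc4O3)[C@@H](C(C)C)CC[C@]12C | intermediate
20 | (1R,3aR,4S,8aS)-3a,6-dimethyl-1-(propan-2-yl)-1,2,3,3a,4,7,8,8a-octahydroazulene-4,8a-diol | O[C@H]1C=C(C)CC[C@]2(O)[C@@H](C(C)C)CC[C@]12C | intermediate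
21 | 4-methoxybenzoyl chloride | COc1ccc(C(Cl)=O)cc1 | starting material
22 | (1R,3aR,4S,8aS)-8a-hydroxy-3a,6-dimethyl-1-(propan-2-yl)-1,2,3,3a,4,7,8,8a-octahydroazulen-4-yl 4-methoxybenzoate | COc1ccc(C(=O)O[C@H]2C=C(C)CC[C@]3(O)[C@@H](C(C)C)CC[C@]23C)cc1 | target

**Count**

Total steps: 11. Longest linear sequence: 11 steps (1 → 22).

**Steps most likely to fail**

Step 3 (proposed new method). The copper complex may activate the ketone too weakly, or may distinguish the two carbonyl groups poorly, so that the product forms slowly or with low enantiomeric purity. The fallback uses known chemistry and sets out from 6. Oxazaborolidine mono-reduction with (S)-2-methyl-CBS-oxazaborolidine and catecholborane in toluene at −78 °C should give (2R,3R)-3-hydroxy-2-methyl-2-(4-methylpent-3-en-1-yl)cyclohexan-1-one F1. The catalyst fixes the R carbinol carbon and hydride enters anti to the longer side chain; the minor diastereomer, which belongs to the mirror-image series at the quaternary carbon, is removed by chromatography. Me2AlCl (2.5 equiv) in CH2Cl2 at −78 → 0 °C then closes the five-membered ring on the one remaining ketone by the same ene reaction, giving (1R,3aR,4R,7aS)-3a-methyl-1-(prop-1-en-2-yl)octahydro-1H-indene-4,7a-diol F2. Dess–Martin periodinane oxidises the secondary alcohol, and the route is rejoined at 7.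

Step 8. Hydrogen transfer to the primary radical may outrun its addition to the carbonyl group (simple deiodination), or the precursor may be hard to supply through steps 6 and 7. The fallback is the Ito–Saegusa ring enlargement and sets out from 10. TMSOTf and Et3N give the (1R,3aS,7aS)-4,7a-bis(trimethylsilyloxy) enol ether of 10 F3, since only the C8 flank can enolise. Et2Zn and CH2I2 cyclopropanate the electron-rich enol ether to the siloxycyclopropane F4. FeCl3 in DMF opens it by one-electron oxidation and cleavage of the internal bond to (1R,3aS,8aS)-6-chloro-8a-hydroxy-3a,6-dimethyl-1-(propan-2-yl)octahydroazulen-4(1H)-one F5, the tertiary silyl ether being lost on acidic work-up. NaOAc in hot MeOH eliminates HCl, and the route is rejoined at 18 (steps 6 to 9 are bypassed).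

Step 10. Facial selectivity of hydride delivery may be poor or reversed: a conformational analysis suggests the substrate itself prefers attack on the face of the angular groups, so the catalyst has to override it. The fallback sets out from 18 and makes the other epimer on purpose. Me4NBH(OAc)3 in MeCN–AcOH at −20 °C delivers hydride internally from the tertiary hydroxyl to give (1R,3aR,4R,8aS)-3a,6-dimethyl-1-(propan-2-yl)-1,2,3,3a,4,7,8,8a-octahydroazulene-4,8a-diol F6. Mitsunobu esterification with 4-methoxybenzoic acid, PPh3 and DIAD in toluene then inverts C10 and installs the ester in one operation. The route is rejoined at 22 (step 11 is bypassed).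

**Further compounds**

F1 | step 3 | (2R,3R)-3-hydroxy-2-methyl-2-(4-methylpent-3-en-1-yl)cyclohexan-1-one | O[C@@H]1CCCC(=O)[C@@]1(CCC=C(C)C)C
F2 | step 3 | (1R,3aR,4R,7aS)-3a-methyl-1-(prop-1-en-2-yl)octahydro-1H-indene-4,7a-diol | O[C@@H]1CCC[C@]2(O)[C@@H](C(C)=C)CC[C@]12C
F3 | step 8 | (1R,3aS,7aS)-3a,5-dimethyl-1-(propan-2-yl)-4,7a-bis(trimethylsilyloxy)-2,3,3a,6,7,7a-hexahydro-1H-indene | C[Si](C)(C)OC1=C(C)CC[C@]2(O[Si](C)(C)C)[C@@H](C(C)C)CC[C@]12C
F4 | step 8 | siloxycyclopropane from F3 (CH2 bridging indene C-4 and C-5, isomer mixture at the cyclopropane) | C[Si](C)(C)OC13CC3(C)CC[C@]2(O[Si](C)(C)C)[C@@H](C(C)C)CC[C@]12C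
F5 | step 8 | (1R,3aS,8aS)-6-chloro-8a-hydroxy-3a,6-dimethyl-1-(propan-2-yl)octahydroazulen-4(1H)-one, both C-6 epimers | O=C1CC(C)(Cl)CC[C@]2(O)[C@@H](C(C)C)CC[C@]12C
F6 | step 10 | (1R,3aR,4R,8aS)-3a,6-dimethyl-1-(propan-2-yl)-1,2,3,3a,4,7,8,8a-octahydroazulene-4,8a-diol | O[C@@H]1C=C(C)CC[C@]2(O)[C@@H](C(C)C)CC[C@]12C
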